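**Plan**

- Numbering: unprimed atoms belong to the 7-methoxy NH-indole, primed atoms to the indole bound through N1' to C4. The retrosynthesis removes C3–Br and C3'–Br first, then cuts N1–C2 and C3–C3a (a vinyl unit added to a nitroarene), then takes the primed benzo ring back to a 5'-bromo-4'-oxotetrahydroindole, and last cuts N1'–C2' and N1'–C7a'.
- Enabling feature: N1' has three carbon neighbours, C2' and C7a' of its own pyrrole ring and the crowded C4. C4 can be the ipso carbon of an aniline, so N1'–C4 is never made, and both ring bonds to N1' come from condensing that aniline with a 1,4-dicarbonyl (aldehyde carbon = C2', ring ketone carbon = C7a'). The second ring ketone stays as C4'=O, which leaves C5' as the only enolisable carbon and so the only site for bromine.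
- Forward order: the six-membered carbocycle is bought as cyclohexane-1,3-dione; the primed pyrrole ring closes in step 4; the carbocycle is brominated at C5' and aromatised in steps 5–7; the unprimed pyrrole ring closes in step 8; C3 and C3' are brominated last.
- Stereochemistry: the target has no stereocentre. The transient centres (C2' in 8, C5' in 10, C4'/C5' in 11) are racemic and are destroyed by dehydration or aromatisation.

Key step: step 4

Assumption: the target is written without stereodescriptors, so the N1'–C4 axis is treated as stereochemically undefined and no control of it is attempted.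

**Route**

Step 1
Reactants: 1 4-methoxy-3-nitroaniline
Product: 2 2-bromo-4-methoxy-5-nitroaniline
Conditions: NBS (1.0 equiv), MeCN, 0 °C to rt
Reagents that add atoms: N-bromosuccinimide, O=C1CCC(=O)N1Br
Why: Electrophilic aromatic bromination in which the free amino group controls orientation; its para position carries OMe and the ortho carbon between NH2 and NO2 is shielded, so bromine should enter the other ortho carbon (C6 of 1, which is C2 of 2).

Step 2
Reactants: 3 cyclohexane-1,3-dione
Product: 4 2-(prop-2-en-1-yl)cyclohexane-1,3-dione
Conditions: allyl bromide, KOH, H2O, Cu powder (cat.), rt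
Reagents that add atoms: allyl bromide, C=CCBr
Why: C-alkylation of the 1,3-dione enolate with an allylic halide in water, where solvation of the enolate oxygens favours attack through carbon, and a slight excess of 3 limits double allylation.

Step 3
Reactants: 4 2-(prop-2-en-1-yl)cyclohexane-1,3-dione
Product: 6 2-(2-oxoethyl)cyclohexane-1,3-dione, via secondary ozonide 5 (not isolated)
Conditions: O3 (about 1 equiv, Sudan Red 7B end point), CH2Cl2, −78 °C; then PPh3, −78 °C to rt
Reagents that add atoms: ozone, [O-][O+]=O
Why: Ozonolysis with reductive work-up (Criegee mechanism), in which the isolated terminal alkene should be consumed before the carbonyl-conjugated enol double bond when ozone is limited to one equivalent; 6 equilibrates with its enol and cyclic hemiacetal forms and is carried on crude.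

Step 4
Reactants: 2 2-bromo-4-methoxy-5-nitroaniline; 6 2-(2-oxoethyl)cyclohexane-1,3-dione
Product: 9 1-(2-bromo-4-methoxy-5-nitrophenyl)-1,5,6,7-tetrahydro-4H-indol-4-one, via enaminone aldehyde 7 (not isolated), via cyclic hemiaminal 8 (not isolated)
Conditions: AcOH, 90 °C
Reagents that add atoms: none
Why: Paal–Knorr pyrrole synthesis: the amino group of 2 condenses with one of the two equivalent ring carbonyls of 6 (a vinylogous acid, so the step is amide-like and favourable even for a weak nucleophile) to give vinylogous amide 7, whose nitrogen adds to the side-chain aldehyde to form hemiaminal 8, and acid-catalysed loss of water then aromatises the five-membered ring. The closest known reaction type is the condensation of 2-(2-oxoalkyl)cyclohexane-1,3-diones with anilines to 1-aryl-4-oxo-4,5,6,7-tetrahydroindoles. The pyrrole ring closes by 5-exo-trig attack of nitrogen on the aldehyde carbon (N1'–C2'), N1'–C7a' having been made in the preceding condensation. No stereocentre is created in 9, because the carbinol carbon of 8 is lost on dehydration. The selectivity needed is ring closure through nitrogen and not oxygen (6 alone can cyclodehydrate to the furan); it should be secured by the weak acid AcOH, a slight excess of 2 and the thermodynamic preference for the vinylogous amide. Regiochemistry is not an issue, since the two ring carbonyls of 6 are equivalent and the one left over becomes the C4' ketone.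

Step 5
Reactants: 9 1-(2-bromo-4-methoxy-5-nitrophenyl)-1,5,6,7-tetrahydro-4H-indol-4-one
Product: 10 5-bromo-1-(2-bromo-4-methoxy-5-nitrophenyl)-1,5,6,7-tetrahydro-4H-indol-4-one (racemic)
Conditions: CuBr2 (2.1 equiv), EtOAc–CHCl3 (1:1), reflux
Reagents that add atoms: copper dibromide CuBr2, [Cu+2].[Br-].[Br-]
Why: α-Bromination of a ketone through its enol with CuBr2; C5' is the only enolisable α-carbon (the other, C3a', is part of the pyrrole) and the pyrrole ring is deactivated by the conjugated C4' carbonyl and the nitroaryl group on nitrogen, while the racemic C5' centre is erased in step 6.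

Step 6
Reactants: 10 5-bromo-1-(2-bromo-4-methoxy-5-nitrophenyl)-1,5,6,7-tetrahydro-4H-indol-4-one
Product: 12 5-bromo-1-(2-bromo-4-methoxy-5-nitrophenyl)-6,7-dihydro-1H-indole, via bromohydrin 11 (not isolated)
Conditions: NaBH4, MeOH–THF, 0 °C; aqueous work-up; then TsOH·H2O (cat.), toluene, 70 °C
Reagents that add atoms: none
Why: Hydride reduction of the α-bromoketone to bromohydrin 11 followed by acid-catalysed E1 dehydration; the C4' cation is stabilised by the pyrrole nitrogen and its only β-hydrogen sits on C5', so the C4'=C5' vinyl bromide should result (the 2-bromo-1-tetralone to 3-bromo-1,2-dihydronaphthalene sequence is the model), whatever the diastereomer composition of 11.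

Step 7
Reactants: 12 5-bromo-1-(2-bromo-4-methoxy-5-nitrophenyl)-6,7-dihydro-1H-indole
Product: 13 5-bromo-1-(2-bromo-4-methoxy-5-nitrophenyl)-1H-indole
Conditions: DDQ (1.1 equiv), 1,4-dioxane, rt
Reagents that add atoms: none
Why: Quinone dehydrogenation of a 6,7-dihydroindole (hydride abstraction from C7' next to the pyrrole, then loss of the C6' proton), driven by formation of the benzene ring and leaving the vinylic C–Br bond as the C5' aryl bromide.

Step 8
Reactants: 13 5-bromo-1-(2-bromo-4-methoxy-5-nitrophenyl)-1H-indole
Product: 15 5-bromo-4-(5-bromo-1H-indol-1-yl)-7-methoxy-1H-indole, via nitrosoarene 14 (not isolated)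
Conditions: CH2=CHMgBr (3.5 equiv), THF, −45 °C; then aq. NH4Cl
Reagents that add atoms: vinylmagnesium bromide, C=C[Mg]Br
Why: Bartoli indole synthesis: the first equivalent of Grignard reagent reduces the nitro group to nitrosoarene 14, the second adds at the nitroso oxygen, and a [3,3]-sigmatropic shift to the only free ortho carbon followed by ring closure and loss of water forms C3–C3a and N1–C2; the ortho methoxy group is the required ortho substituent and ends as C7–OMe, and aryl bromides are inert to the vinyl Grignard reagent at this temperature.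

Step 9
Reactants: 15 5-bromo-4-(5-bromo-1H-indol-1-yl)-7-methoxy-1H-indole
Product: 17 rivularin B, via tribromide 16 (not isolated)
Conditions: NBS (2.05 equiv), DMF, −20 to 0 °C, dark
Reagents that add atoms: N-bromosuccinimide, O=C1CCC(=O)N1Br
Why: Electrophilic bromination of indoles at C3 with NBS; C3 and C3' are the enamine-type, most nucleophilic carbons of the two indole units (the NH indole should react first to give 16), and C2, C2' and C6 are much less reactive at low temperature, so two equivalents should stop at the tetrabromide.

**Compound list**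

1 | 4-methoxy-3-nitroaniline | COc1ccc(N)cc1[N+](=O)[O-] | starting material
2 | 2-bromo-4-methoxy-5-nitroaniline | COc1cc(Br)c(N)cc1[N+](=O)[O-] | intermediate
3 | cyclohexane-1,3-dione | O=C1CCCC(=O)C1 | starting material
4 | 2-(prop-2-en-1-yl)cyclohexane-1,3-dione | C=CCC1C(=O)CCCC1=O | intermediate
5 | 2-[(1,2,4-trioxolan-3-yl)methyl]cyclohexane-1,3-dione (secondary ozonide, racemic, not isolated) | O=C1CCCC(=O)C1CC1OCOO1 | intermediate
6 | 2-(2-oxoethyl)cyclohexane-1,3-dione (drawn as the triketone; in equilibrium with enol and cyclic hemiacetal forms) | O=CCC1C(=O)CCCC1=O | intermediate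
7 | 3-[(2-bromo-4-methoxy-5-nitrophenyl)amino]-2-(2-oxoethyl)cyclohex-2-en-1-one (not isolated) | COc1cc(Br)c(NC2=C(CC=O)C(=O)CCC2)cc1[N+](=O)[O-] | intermediate
8 | 1-(2-bromo-4-methoxy-5-nitrophenyl)-2-hydroxy-1,2,3,5,6,7-hexahydro-4H-indol-4-one (racemic, not isolated) | COc1cc(Br)c(N2C(O)CC3=C2CCCC3=O)cc1[N+](=O)[O-] | intermediate
9 | 1-(2-bromo-4-methoxy-5-nitrophenyl)-1,5,6,7-tetrahydro-4H-indol-4-one | COc1cc(Br)c(-n2ccc3c2CCCC3=O)cc1[N+](=O)[O-] | intermediate
10 | 5-bromo-1-(2-bromo-4-methoxy-5-nitrophenyl)-1,5,6,7-tetrahydro-4H-indol-4-one (racemic) | COc1cc(Br)c(-n2ccc3c2CCC(Br)C3=O)cc1[N+](=O)[O-] | intermediate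
11 | 5-bromo-1-(2-bromo-4-methoxy-5-nitrophenyl)-4,5,6,7-tetrahydro-1H-indol-4-ol (racemic mixture of diastereomers, not isolated) | COc1cc(Br)c(-n2ccc3c2CCC(Br)C3O)cc1[N+](=O)[O-] | intermediate
12 | 5-bromo-1-(2-bromo-4-methoxy-5-nitrophenyl)-6,7-dihydro-1H-indole | COc1cc(Br)c(-n2ccc3c2CCC(Br)=C3)cc1[N+](=O)[O-] | intermediate
13 | 5-bromo-1-(2-bromo-4-methoxy-5-nitrophenyl)-1H-indole | COc1cc(Br)c(-n2ccc3cc(Br)ccc32)cc1[N+](=O)[O-] | intermediate
14 | 5-bromo-1-(2-bromo-4-methoxy-5-nitrosophenyl)-1H-indole (not isolated) | COc1cc(Br)c(-n2ccc3cc(Br)ccc32)cc1N=O | intermediate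
15 | 5-bromo-4-(5-bromo-1H-indol-1-yl)-7-methoxy-1H-indole | COc1cc(Br)c(-n2ccc3cc(Br)ccc32)c2cc[nH]c12 | intermediate
16 | 3,5-dibromo-4-(5-bromo-1H-indol-1-yl)-7-methoxy-1H-indole (not isolated) | COc1cc(Br)c(-n2ccc3cc(Br)ccc32)c2c(Br)c[nH]c12 | intermediate
17 | rivularin B, 3,5-dibromo-4-(3,5-dibromo-1H-indol-1-yl)-7-methoxy-1H-indole | COc1cc(Br)c(-n2cc(Br)c3cc(Br)ccc32)c2c(Br)c[nH]c12 | target

**Count**

Total steps: 9. Longest linear sequence: 8 steps (3 to 17 through steps 2–9); the aniline branch adds step 1.

**Steps most likely to fail**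

Step 8. Addition of the Grignard reagent to the aromatic ring, or plain reduction of the nitro group to the amine, may outrun O-vinylation and the sigmatropic shift into the crowded ortho carbon; a methoxy group is also a weaker ortho promoter than a halogen. The fallback builds the second pyrrole ring from an ortho-alkynylaniline; it sets out from 13 and comes back to the route at 17.
- 13 would first be brominated at C3' with NBS (1 equiv, DMF, 0 °C) to 3,5-dibromo-1-(2-bromo-4-methoxy-5-nitrophenyl)-1H-indole F1, so that the primed indole no longer competes for electrophiles.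
- Reduction of the nitro group with Fe powder and NH4Cl in aqueous EtOH at 70 °C should give 4-bromo-5-(3,5-dibromo-1H-indol-1-yl)-2-methoxyaniline F2.
- Iodination with NIS in MeCN at the only open ortho position of the amino group should give 4-bromo-3-(3,5-dibromo-1H-indol-1-yl)-2-iodo-6-methoxyaniline F3.
- Sonogashira coupling with trimethylsilylacetylene (Pd(PPh3)2Cl2, CuI, Et3N, rt), selective for C–I over C–Br, should give 4-bromo-3-(3,5-dibromo-1H-indol-1-yl)-6-methoxy-2-[(trimethylsilyl)ethynyl]aniline F4.
- KOt-Bu in NMP at rt should remove silicon and close the ring by 5-endo-dig attack of the anilide nitrogen, giving 5-bromo-4-(3,5-dibromo-1H-indol-1-yl)-7-methoxy-1H-indole F5.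
- One equivalent of NBS (DMF, 0 °C) then brominates C3 and delivers 17.

Step 4. Condensation of the hindered, weakly nucleophilic aniline may be slower than acid-catalysed ring closure of 6 through oxygen or aldol self-condensation of the aldehyde. The fallback makes the two N1' ring bonds in separate operations; it sets out from 2 and 3 and comes back at 9.
- 2 and 3 would be condensed under water removal (TsOH·H2O cat., toluene, Dean–Stark) to the vinylogous amide 3-[(2-bromo-4-methoxy-5-nitrophenyl)amino]cyclohex-2-en-1-one F6, which forms N1'–C7a'.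
- A Hantzsch-type pyrrole annulation of F6 with aqueous chloroacetaldehyde (NaHCO3, EtOH, 70 °C) then supplies C2' and C3': aldol attack of the enaminone α-carbon on the aldehyde, N-alkylation by the chloromethyl carbon, and dehydration to 9.

Step 3. Ozone may attack the enol double bond of the dione in competition with the terminal alkene, leading to over-oxidation and ring cleavage. The fallback avoids any oxidative cleavage; it sets out from 3 and comes back at 6.
- Oxidative radical addition of 3 to ethyl vinyl ether with (NH4)2Ce(NO3)6 and NaHCO3 in MeCN at 0 °C should give the cyclic acetal 2-ethoxy-3,5,6,7-tetrahydro-1-benzofuran-4(2H)-one F7 (racemic).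
- Hydrolysis of F7 with aqueous HCl in THF at rt releases 6.

**Further compounds**

F1 | step 8 | 3,5-dibromo-1-(2-bromo-4-methoxy-5-nitrophenyl)-1H-indole | COc1cc(Br)c(-n2cc(Br)c3cc(Br)ccc32)cc1[N+](=O)[O-]
F2 | step 8 | 4-bromo-5-(3,5-dibromo-1H-indol-1-yl)-2-methoxyaniline | COc1cc(Br)c(-n2cc(Br)c3cc(Br)ccc32)cc1N
F3 | step 8 | 4-bromo-3-(3,5-dibromo-1H-indol-1-yl)-2-iodo-6-methoxyaniline | COc1cc(Br)c(-n2cc(Br)c3cc(Br)ccc32)c(I)c1N
F4 | step 8 | 4-bromo-3-(3,5-dibromo-1H-indol-1-yl)-6-methoxy-2-[(trimethylsilyl)ethynyl]aniline | COc1cc(Br)c(-n2cc(Br)c3cc(Br)ccc32)c(C#C[Si](C)(C)C)c1N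
F5 | step 8 | 5-bromo-4-(3,5-dibromo-1H-indol-1-yl)-7-methoxy-1H-indole | COc1cc(Br)c(-n2cc(Br)c3cc(Br)ccc32)c2cc[nH]c12
F6 | step 4 | 3-[(2-bromo-4-methoxy-5-nitrophenyl)amino]cyclohex-2-en-1-one | COc1cc(Br)c(NC2=CC(=O)CCC2)cc1[N+](=O)[O-]
F7 | step 3 | 2-ethoxy-3,5,6,7-tetrahydro-1-benzofuran-4(2H)-one (racemic) | CCOC1CC2=C(O1)CCCC2=O
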